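**Retrosynthetic overview**

1. Target 31 comes from 30 by one hydrogenation (ring alkene and benzyl ether). 30 is cut at the ketone C(=O)–CH2 bond into ring acid 19 and iodide 27 (Negishi acylation).
2. 27 comes from iodo acid 24 (bought stereocentre in hemiester 20, via lactone 22) and 3-O-benzyl-sn-glycerol 25. 19 comes from ring diester 14 by turning its CH2CO2R arm into the 3-oxobutyl arm.
3. Key disconnection: the only carbocycle is split into two three-carbon units. Ring bond C4–C5 is made as a cis alkene (Wittig) and ring bond C1–C2 by intramolecular Michael addition, in one flask, from phosphonium salt 10 and aldehyde–enoate 6.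
4. Enabling feature: ring C3 is a quaternary CMe2 between C4 and C2, so the C4–C3–C2 unit can be a non-enolisable aldehyde/enoate bis-electrophile. Ring C1 is α to the ketone carbonyl, so the C1–C6–C5 unit can be an ester-enolate/ylide bis-nucleophile. The enoate carries an 8-phenylmenthyl group that controls both ring stereocentres.
5. Ring order: the six-membered ring is the only ring closed, in step 6.

Key step: step 6

Remark: ring atoms are numbered as in the target name (C1 quaternary carbon with CH3 and the keto chain, C2 the CH with the 3-oxobutyl arm, C3 the CMe2 carbon, C4–C6 the CH2 groups). The stages of step 6 run in one flask and count as one step. Compounds 1, 16, 20 and 25 are assumed to be purchasable.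

**Route**

Step 1
Reactants: 1 (1R,2S,5R)-5-methyl-2-(2-phenylpropan-2-yl)cyclohexan-1-ol; 2 2-(diethoxyphosphoryl)acetic acid
Product: 3 (1R,2S,5R)-5-methyl-2-(2-phenylpropan-2-yl)cyclohexyl 2-(diethoxyphosphoryl)acetate
Conditions: DCC, DMAP (cat.), CH2Cl2, 0 °C → rt
Reagents that add atoms: none
Why: Steglich esterification of the secondary alcohol with the phosphonoacetic acid; no stereocentre is touched.

Step 2
Reactants: 3; 4 3-hydroxy-2,2-dimethylpropanal
Product: 5 (1R,2S,5R)-5-methyl-2-(2-phenylpropan-2-yl)cyclohexyl (E)-5-hydroxy-4,4-dimethylpent-2-enoate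
Conditions: LiCl, DBU, MeCN, rt
Reagents that add atoms: none
Why: Horner–Wadsworth–Emmons olefination under mild LiCl/amine conditions should give the (E)-enoate from the non-enolisable aldehyde and leave the neopentyl alcohol alone.

Step 3
Reactants: 5
Product: 6 (1R,2S,5R)-5-methyl-2-(2-phenylpropan-2-yl)cyclohexyl (E)-4,4-dimethyl-5-oxopent-2-enoate
Conditions: TEMPO (cat.), PhI(OAc)2, CH2Cl2, rt
Reagents that add atoms: none
Why: Oxoammonium (TEMPO) oxidation of the primary alcohol should stop at the aldehyde, which has no α-hydrogen and cannot enolise.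

Step 4
Reactants: 7 3-methyldihydrofuran-2(3H)-one (racemic); 8 triphenylphosphine hydrobromide
Product: 9 (3-carboxybutyl)triphenylphosphonium bromide (racemic)
Conditions: neat melt, 160–170 °C
Reagents that add atoms: none
Why: Bromide opens the lactone at the O–CH2 carbon and triphenylphosphine displaces the primary bromide (SN2, phosphonium salt formation).

Step 5
Reactants: 9
Product: 10 (4-tert-butoxy-3-methyl-4-oxobutyl)triphenylphosphonium bromide (racemic)
Conditions: 2-methylpropene (excess), H2SO4 (cat.), CH2Cl2, sealed vessel, rt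
Reagents that add atoms: 2-methylpropene CC(C)=C
Why: Acid-catalysed addition of the carboxylic acid to isobutene gives the bulky tert-butyl ester that step 6 needs.

Step 6
Reactants: 10; 6
Product: 14 (1R,2S,5R)-5-methyl-2-(2-phenylpropan-2-yl)cyclohexyl 2-[(1R,6R)-6-(tert-butoxycarbonyl)-2,2,6-trimethylcyclohex-3-en-1-yl]acetate, via phosphonium ylide 11 (not isolated), via Z-configured diene diester 12 (not isolated), via lithium ester enolate 13 (not isolated)
Conditions: 10, KN(SiMe3)2 (1.05 equiv), THF, −78 → 0 °C; 6, −78 → 0 °C; then LiN(SiMe3)2 (1.5 equiv), −78 → −20 °C; aq. NH4Cl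
Reagents that add atoms: none
Why: A Wittig olefination is followed in the same flask by an intramolecular Michael addition (formal three-carbon plus three-carbon annulation): ylide 11 adds to the non-enolisable α-quaternary aldehyde of 6 under salt-free conditions to give the (Z)-alkene 12 (ring bond C4=C5), and the lithium enolate 13 of the tert-butyl ester then attacks the enoate β-carbon to form ring bond C1–C2. The closest known reaction types are Z-selective Wittig reactions of ester-bearing alkylidenephosphoranes with hindered aldehydes and ester-enolate Michael cyclisations onto enoates of 8-phenylmenthol. The ring closes in a 6-exo-trig mode, helped by the cis double bond and the gem-dimethyl group, which hold the enolate carbon next to the acceptor. Ring C2 is set by the auxiliary: in the closed, lithium-bridged transition state the enoate is s-cis and the face on the side of the 2-phenylpropan-2-yl group is covered by the phenyl ring, so C1 should add to the open face. Ring C1 (quaternary) is set relative to C2 by the chair-like transition state in which the large metal-bound tert-butoxy enolate and the acceptor arm are both pseudo-equatorial and the methyl group pseudo-axial, which places the ester trans to the CH2CO2R arm. The step needs Z-selectivity (only the Z-alkene can close), aldehyde-over-enoate chemoselectivity of the ylide and kinetic control of the Michael step; these are secured by the non-stabilised ylide with a potassium base at −78 °C, by the absence of any enolisable position in 6 (ring C3 is quaternary) and by cyclisation below −20 °C, where the product enolate should not revert.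

Step 7
Reactants: 14
Product: 15 tert-butyl (1R,6R)-1,5,5-trimethyl-6-(2-oxoethyl)cyclohex-3-ene-1-carboxylate
Conditions: iBu2AlH (1.1 equiv), toluene, −78 °C; aq. potassium sodium tartrate
Reagents that add atoms: none
Why: Partial reduction of the unhindered CH2-ester to the aldehyde through the aluminium hemiacetal that is stable at −78 °C; the tert-butyl ester on the quaternary carbon is too hindered to react and the auxiliary alcohol is released for recovery.

Step 8
Reactants: 15; 16 (1-methoxyethyl)triphenylphosphonium chloride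
Product: 18 tert-butyl (1R,6R)-6-(3-methoxybut-2-en-1-yl)-1,5,5-trimethylcyclohex-3-ene-1-carboxylate (E/Z mixture), via methoxyethylidene ylide 17 (not isolated)
Conditions: 16, KN(SiMe3)2, THF, 0 °C; then 15, −78 °C → rt
Reagents that add atoms: none
Why: Wittig olefination with the α-methoxy ylide turns the aldehyde into a methyl enol ether, a masked methyl ketone one carbon longer; the alkene geometry is irrelevant.

Step 9
Reactants: 18
Product: 19 (1R,6R)-1,5,5-trimethyl-6-(3-oxobutyl)cyclohex-3-ene-1-carboxylic acid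
Conditions: CF3CO2H, CH2Cl2, H2O (excess), 0 °C → rt
Reagents that add atoms: water O
Why: Acid hydrolysis of the enol ether to the methyl ketone and acidolysis of the tert-butyl ester (loss of isobutene) in one operation; neither ring stereocentre is α to a carbonyl with a hydrogen, so none can epimerise.

Step 10
Reactants: 20 (3R)-5-methoxy-3-methyl-5-oxopentanoic acid
Product: 22 (4R)-4-methyltetrahydro-2H-pyran-2-one, via hydroxy ester 21 (not isolated)
Conditions: BH3·SMe2, THF, 0 °C → rt; MeOH; then TsOH (cat.), toluene, 80 °C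
Reagents that add atoms: none
Why: Chemoselective borane reduction of the carboxylic acid beside the methyl ester, then acid-catalysed lactonisation; the bought stereocentre is untouched.

Step 11
Reactants: 22
Product: 24 (3S)-5-iodo-3-methylpentanoic acid, via trimethylsilyl ester 23 (not isolated)
Conditions: Me3SiI (1.2 equiv), CH2Cl2, rt; then H2O
Reagents that add atoms: iodotrimethylsilane C[Si](C)(C)I
Why: Silyl activation of the lactone carbonyl and SN2 attack of iodide at the O–CH2 carbon open the ring; hydrolysis of the silyl ester gives the ω-iodo acid (the descriptor changes only because iodine raises the priority of that arm).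

Step 12
Reactants: 24; 25 (2R)-3-(benzyloxy)propane-1,2-diol
Product: 26 (2S)-3-(benzyloxy)-2-hydroxypropyl (3S)-5-iodo-3-methylpentanoate
Conditions: EDC·HCl, DMAP (cat.), CH2Cl2, −20 → 0 °C
Reagents that add atoms: none
Why: Carbodiimide (Steglich-type) esterification should take the primary hydroxyl in preference to the secondary one at low temperature; the glycerol stereocentre comes from 25.

Step 13
Reactants: 26
Product: 27 (2S)-2-acetoxy-3-(benzyloxy)propyl (3S)-5-iodo-3-methylpentanoate
Conditions: Ac2O, pyridine, DMAP (cat.), CH2Cl2, 0 °C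
Reagents that add atoms: acetic anhydride CC(=O)OC(C)=O
Why: Acetylation of the remaining secondary alcohol; with no free hydroxyl left, acyl migration cannot occur.

Step 14
Reactants: 19; 27
Product: 30 (2S)-2-acetoxy-3-(benzyloxy)propyl (3R)-3-methyl-6-oxo-6-[(1R,6R)-1,5,5-trimethyl-6-(3-oxobutyl)cyclohex-3-en-1-yl]hexanoate, via acid chloride 28 (not isolated), via alkylzinc iodide 29 (not isolated)
Conditions: 19, (COCl)2, DMF (cat.), CH2Cl2, 0 °C → rt, evaporate; separately 27, Zn (activated), LiCl, THF, 40 °C; then Pd(PPh3)4 (5 mol %), THF, 0 °C → rt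
Reagents that add atoms: none
Why: Negishi acylation: zerovalent palladium inserts into the acid chloride, the ester-tolerant alkylzinc iodide transmetalates and reductive elimination gives the hindered ketone, leaving the methyl ketone, esters and alkene untouched; no stereocentre is affected.

Step 15
Reactants: 30
Product: 31 (2S)-2-acetoxy-3-hydroxypropyl (3R)-3-methyl-6-oxo-6-[(1R,2R)-1,3,3-trimethyl-2-(3-oxobutyl)cyclohexyl]hexanoate
Conditions: H2 (1 atm), Pd/C, EtOAc, rt
Reagents that add atoms: none
Why: Heterogeneous hydrogenation saturates the ring alkene (no new stereocentre) and hydrogenolyses the benzyl ether under neutral conditions, which should keep the 2-acetate from migrating to the freed primary hydroxyl.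

**Compound list**

1 | (1R,2S,5R)-5-methyl-2-(2-phenylpropan-2-yl)cyclohexan-1-ol | O[C@@H]1C[C@H](C)CC[C@H]1C(C)(C)c1ccccc1 | starting material
2 | 2-(diethoxyphosphoryl)acetic acid | OC(=O)CP(=O)(OCC)OCC | starting material
3 | (1R,2S,5R)-5-methyl-2-(2-phenylpropan-2-yl)cyclohexyl 2-(diethoxyphosphoryl)acetate | CCOP(=O)(OCC)CC(=O)O[C@@H]1C[C@H](C)CC[C@H]1C(C)(C)c1ccccc1 | intermediate
4 | 3-hydroxy-2,2-dimethylpropanal | OCC(C)(C)C=O | starting material
5 | (1R,2S,5R)-5-methyl-2-(2-phenylpropan-2-yl)cyclohexyl (E)-5-hydroxy-4,4-dimethylpent-2-enoate | OCC(C)(C)/C=C/C(=O)O[C@@H]1C[C@H](C)CC[C@H]1C(C)(C)c1ccccc1 | intermediate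
6 | (1R,2S,5R)-5-methyl-2-(2-phenylpropan-2-yl)cyclohexyl (E)-4,4-dimethyl-5-oxopent-2-enoate | O=CC(C)(C)/C=C/C(=O)O[C@@H]1C[C@H](C)CC[C@H]1C(C)(C)c1ccccc1 | intermediate
7 | 3-methyldihydrofuran-2(3H)-one (racemic) | CC1CCOC1=O | starting material
8 | triphenylphosphine hydrobromide | [Br-].[PH+](c1ccccc1)(c1ccccc1)c1ccccc1 | starting material
9 | (3-carboxybutyl)triphenylphosphonium bromide (racemic) | CC(CC[P+](c1ccccc1)(c1ccccc1)c1ccccc1)C(=O)O.[Br-] | intermediate
10 | (4-tert-butoxy-3-methyl-4-oxobutyl)triphenylphosphonium bromide (racemic) | CC(CC[P+](c1ccccc1)(c1ccccc1)c1ccccc1)C(=O)OC(C)(C)C.[Br-] | intermediate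
11 | tert-butyl 2-methyl-4-(triphenyl-λ5-phosphanylidene)butanoate (ylide) | CC(CC=P(c1ccccc1)(c1ccccc1)c1ccccc1)C(=O)OC(C)(C)C | intermediate
12 | 1-tert-butyl 9-[(1R,2S,5R)-5-methyl-2-(2-phenylpropan-2-yl)cyclohexyl] (4Z,7E)-2,6,6-trimethylnona-4,7-dienedioate (both C2 epimers) | CC(C/C=C\C(C)(C)/C=C/C(=O)O[C@@H]1C[C@H](C)CC[C@H]1C(C)(C)c1ccccc1)C(=O)OC(C)(C)C | intermediate
13 | lithium enolate of 12 at the tert-butyl ester | [Li]OC(OC(C)(C)C)=C(C)C/C=C\C(C)(C)/C=C/C(=O)O[C@@H]1C[C@H](C)CC[C@H]1C(C)(C)c1ccccc1 | intermediate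
14 | (1R,2S,5R)-5-methyl-2-(2-phenylpropan-2-yl)cyclohexyl 2-[(1R,6R)-6-(tert-butoxycarbonyl)-2,2,6-trimethylcyclohex-3-en-1-yl]acetate | O=C(C[C@@H]1C(C)(C)C=CC[C@@]1(C)C(=O)OC(C)(C)C)O[C@@H]1C[C@H](C)CC[C@H]1C(C)(C)c1ccccc1 | intermediate
15 | tert-butyl (1R,6R)-1,5,5-trimethyl-6-(2-oxoethyl)cyclohex-3-ene-1-carboxylate | O=CC[C@@H]1C(C)(C)C=CC[C@@]1(C)C(=O)OC(C)(C)C | intermediate
16 | (1-methoxyethyl)triphenylphosphonium chloride | COC(C)[P+](c1ccccc1)(c1ccccc1)c1ccccc1.[Cl-] | starting material
17 | (1-methoxyethylidene)triphenyl-λ5-phosphane (ylide) | COC(C)=P(c1ccccc1)(c1ccccc1)c1ccccc1 | intermediate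
18 | tert-butyl (1R,6R)-6-(3-methoxybut-2-en-1-yl)-1,5,5-trimethylcyclohex-3-ene-1-carboxylate (E/Z mixture) | COC(C)=CC[C@@H]1C(C)(C)C=CC[C@@]1(C)C(=O)OC(C)(C)C | intermediate
19 | (1R,6R)-1,5,5-trimethyl-6-(3-oxobutyl)cyclohex-3-ene-1-carboxylic acid | CC(=O)CC[C@@H]1C(C)(C)C=CC[C@@]1(C)C(=O)O | intermediate
20 | (3R)-5-methoxy-3-methyl-5-oxopentanoic acid | OC(=O)C[C@@H](C)CC(=O)OC | starting material
21 | methyl (3R)-5-hydroxy-3-methylpentanoate | OCC[C@@H](C)CC(=O)OC | intermediate
22 | (4R)-4-methyltetrahydro-2H-pyran-2-one | O=C1C[C@H](C)CCO1 | intermediate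
23 | trimethylsilyl (3S)-5-iodo-3-methylpentanoate | C[Si](C)(C)OC(=O)C[C@H](C)CCI | intermediate
24 | (3S)-5-iodo-3-methylpentanoic acid | OC(=O)C[C@H](C)CCI | intermediate
25 | (2R)-3-(benzyloxy)propane-1,2-diol | OC[C@H](COCc1ccccc1)O | starting material
26 | (2S)-3-(benzyloxy)-2-hydroxypropyl (3S)-5-iodo-3-methylpentanoate | O=C(C[C@H](C)CCI)OC[C@H](COCc1ccccc1)O | intermediate
27 | (2S)-2-acetoxy-3-(benzyloxy)propyl (3S)-5-iodo-3-methylpentanoate | O=C(C[C@H](C)CCI)OC[C@H](COCc1ccccc1)OC(C)=O | intermediate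
28 | (1R,6R)-1,5,5-trimethyl-6-(3-oxobutyl)cyclohex-3-ene-1-carbonyl chloride | CC(=O)CC[C@@H]1C(C)(C)C=CC[C@@]1(C)C(=O)Cl | intermediate
29 | iodozinc reagent of 27: {(3S)-5-[(2S)-2-acetoxy-3-(benzyloxy)propoxy]-3-methyl-5-oxopentyl}zinc iodide | O=C(C[C@H](C)CC[Zn]I)OC[C@H](COCc1ccccc1)OC(C)=O | intermediate
30 | (2S)-2-acetoxy-3-(benzyloxy)propyl (3R)-3-methyl-6-oxo-6-[(1R,6R)-1,5,5-trimethyl-6-(3-oxobutyl)cyclohex-3-en-1-yl]hexanoate | CC(=O)CC[C@@H]1C(C)(C)C=CC[C@@]1(C)C(=O)CC[C@@H](C)CC(=O)OC[C@H](COCc2ccccc2)OC(C)=O | intermediate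
31 | (2S)-2-acetoxy-3-hydroxypropyl (3R)-3-methyl-6-oxo-6-[(1R,2R)-1,3,3-trimethyl-2-(3-oxobutyl)cyclohexyl]hexanoate | CC(=O)CC[C@@H]1C(C)(C)CCC[C@@]1(C)C(=O)CC[C@@H](C)CC(=O)OC[C@H](CO)OC(C)=O | target

**Step count and risks**

Total step count: 15. Longest linear sequence: 9 steps (steps 1, 2, 3, 6, 7, 8, 9, 14, 15).

The three steps most likely to fail:

Step 6. The Michael closure may show poor or reversed facial selectivity if it does not run through the lithium-bridged s-cis arrangement, and the enolate addition may revert before quench. The fallback separates the two events and closes the ring under Lewis acid activation, where the enoate is expected to react through its s-trans conformer in an open transition state; this exposes the other face, so the antipodal auxiliary is used. It sets out from 2, 4 and 10 and comes back to the route at 15. The alcohol (1S,2R,5S)-5-methyl-2-(2-phenylpropan-2-yl)cyclohexan-1-ol F1 is esterified with 2 (DCC, DMAP) to the phosphonate F2. Horner–Wadsworth–Emmons reaction with 4 (LiCl, DBU) gives the hydroxy enoate F3, and TEMPO/PhI(OAc)2 oxidation gives the aldehyde F4. Wittig reaction of F4 with ylide 11 (from 10 and KN(SiMe3)2) gives the Z-configured diene diester F5, which is isolated. LiN(iPr)2 and Me3SiCl at −78 °C convert it into the silyl ketene acetal F6, used crude. EtAlCl2 in CH2Cl2 at −78 °C then effects an intramolecular Mukaiyama–Michael addition to the ring diester F7, which has the ring configuration of 14. Reduction with iBu2AlH as in step 7 gives 15.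

Step 14. Transmetalation to the crowded acyl-palladium species next to the quaternary carbon may be slow, so that decarbonylation or protonation of the zinc reagent takes over. The fallback builds the ketone by addition to an aldehyde and oxidation instead of acyl substitution. It sets out from 18 and 27 and comes back to the route at 30. LiAlH4 in refluxing THF reduces the tert-butyl ester of 18 to the neopentyl alcohol F8, and Dess–Martin periodinane buffered with pyridine gives the aldehyde F9. Addition of the zinc reagent 29 (from 27) in the presence of MgCl2 in THF gives the carbinol F10 as an epimer mixture, and a second buffered Dess–Martin oxidation gives the ketone F11. Mild hydrolysis of the enol ether (pyridinium p-toluenesulfonate, acetone/water) gives 30.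

Step 9. The oxocarbenium ion formed on protonation of the enol ether may be trapped by the ring alkene (Prins-type cyclisation) before water adds. The fallback installs the methyl ketone without an enol ether, by acylation of an alkylzinc. It sets out from 14 and comes back to the route at 19. LiBH4 in THF reduces the auxiliary ester of 14 to the primary alcohol F12, and I2, PPh3 and imidazole give the iodide F13. Zinc insertion (Zn, LiCl, THF) gives the alkylzinc iodide F14, which is acylated with acetyl chloride under Pd(PPh3)4 catalysis to the keto ester F15. CF3CO2H in CH2Cl2 then cleaves only the tert-butyl ester and gives 19.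

Further compounds
F1 | step 6 | (1S,2R,5S)-5-methyl-2-(2-phenylpropan-2-yl)cyclohexan-1-ol | O[C@H]1C[C@@H](C)CC[C@@H]1C(C)(C)c1ccccc1
F2 | step 6 | (1S,2R,5S)-5-methyl-2-(2-phenylpropan-2-yl)cyclohexyl 2-(diethoxyphosphoryl)acetate | CCOP(=O)(OCC)CC(=O)O[C@H]1C[C@@H](C)CC[C@@H]1C(C)(C)c1ccccc1
F3 | step 6 | (1S,2R,5S)-5-methyl-2-(2-phenylpropan-2-yl)cyclohexyl (E)-5-hydroxy-4,4-dimethylpent-2-enoate | OCC(C)(C)/C=C/C(=O)O[C@H]1C[C@@H](C)CC[C@@H]1C(C)(C)c1ccccc1
F4 | step 6 | (1S,2R,5S)-5-methyl-2-(2-phenylpropan-2-yl)cyclohexyl (E)-4,4-dimethyl-5-oxopent-2-enoate | O=CC(C)(C)/C=C/C(=O)O[C@H]1C[C@@H](C)CC[C@@H]1C(C)(C)c1ccccc1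
F5 | step 6 | 1-tert-butyl 9-[(1S,2R,5S)-5-methyl-2-(2-phenylpropan-2-yl)cyclohexyl] (4Z,7E)-2,6,6-trimethylnona-4,7-dienedioate | CC(C/C=C\C(C)(C)/C=C/C(=O)O[C@H]1C[C@@H](C)CC[C@@H]1C(C)(C)c1ccccc1)C(=O)OC(C)(C)C
F6 | step 6 | trimethylsilyl ketene acetal of F5 at the tert-butyl ester | C[Si](C)(C)OC(OC(C)(C)C)=C(C)C/C=C\C(C)(C)/C=C/C(=O)O[C@H]1C[C@@H](C)CC[C@@H]1C(C)(C)c1ccccc1
F7 | step 6 | (1S,2R,5S)-5-methyl-2-(2-phenylpropan-2-yl)cyclohexyl 2-[(1R,6R)-6-(tert-butoxycarbonyl)-2,2,6-trimethylcyclohex-3-en-1-yl]acetate | O=C(C[C@@H]1C(C)(C)C=CC[C@@]1(C)C(=O)OC(C)(C)C)O[C@H]1C[C@@H](C)CC[C@@H]1C(C)(C)c1ccccc1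
F8 | step 14 | [(1R,6R)-6-(3-methoxybut-2-en-1-yl)-1,5,5-trimethylcyclohex-3-en-1-yl]methanol | COC(C)=CC[C@@H]1C(C)(C)C=CC[C@@]1(C)CO
F9 | step 14 | (1R,6R)-6-(3-methoxybut-2-en-1-yl)-1,5,5-trimethylcyclohex-3-ene-1-carbaldehyde | COC(C)=CC[C@@H]1C(C)(C)C=CC[C@@]1(C)C=O
F10 | step 14 | (2S)-2-acetoxy-3-(benzyloxy)propyl (3R)-6-hydroxy-6-[(1R,6R)-6-(3-methoxybut-2-en-1-yl)-1,5,5-trimethylcyclohex-3-en-1-yl]-3-methylhexanoate (epimers at the carbinol) | COC(C)=CC[C@@H]1C(C)(C)C=CC[C@@]1(C)C(O)CC[C@@H](C)CC(=O)OC[C@H](COCc2ccccc2)OC(C)=O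
F11 | step 14 | (2S)-2-acetoxy-3-(benzyloxy)propyl (3R)-6-[(1R,6R)-6-(3-methoxybut-2-en-1-yl)-1,5,5-trimethylcyclohex-3-en-1-yl]-3-methyl-6-oxohexanoate | COC(C)=CC[C@@H]1C(C)(C)C=CC[C@@]1(C)C(=O)CC[C@@H](C)CC(=O)OC[C@H](COCc2ccccc2)OC(C)=O
F12 | step 9 | tert-butyl (1R,6R)-6-(2-hydroxyethyl)-1,5,5-trimethylcyclohex-3-ene-1-carboxylate | OCC[C@@H]1C(C)(C)C=CC[C@@]1(C)C(=O)OC(C)(C)C
F13 | step 9 | tert-butyl (1R,6R)-6-(2-iodoethyl)-1,5,5-trimethylcyclohex-3-ene-1-carboxylate | ICC[C@@H]1C(C)(C)C=CC[C@@]1(C)C(=O)OC(C)(C)C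
F14 | step 9 | iodozinc reagent of F13 | I[Zn]CC[C@@H]1C(C)(C)C=CC[C@@]1(C)C(=O)OC(C)(C)C
F15 | step 9 | tert-butyl (1R,6R)-1,5,5-trimethyl-6-(3-oxobutyl)cyclohex-3-ene-1-carboxylate | CC(=O)CC[C@@H]1C(C)(C)C=CC[C@@]1(C)C(=O)OC(C)(C)C
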